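The constants of this chemistry are not given, so they have to be drawn from the readings.

| flask | Z | D | temperature | remark | time |
|---|---|---|---|---|---|
| gamma | 0.037 M | 0.15 M | 115 °C | run made earlier |  |
| epsilon | 0.14 M | 0.15 M | 148 °C | run made earlier |  |
| zeta | 0.10 M | 0.10 M | 115 °C | run made earlier |  |
| spring | 0.10 M | 0.150 M |  | at 100 °C until 1.0 h, from then on at 160 °C | 5.0 h |
| midnight | 0.030 M | 0.0400 M |  | at 160 °C throughout | 5.0 h |

gamma run (percent of the Z charged)

| time / h | X / % | Z / % |
|---|---|---|
| 0.333 | 6.0 | 87.1 |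
| 1.00 | 16.4 | 79.0 |
| 1.33 | 18.7 | 75.6 |
| 2.50 | 25.7 | 72.1 |

epsilon run (percent of the Z charged)

| time / min | X / % | Z / % |
|---|---|---|
| 8.00 | 12.4 | 86.6 |
| 15.0 | 16.1 | 83.5 |
| 20.0 | 15.5 | 83.5 |
| 30.0 | 17.8 | 81.3 |

zeta run (percent of the Z charged)

| time / h | X / % | Z / % |
|---|---|---|
| 0.200 | 3.1 | 93.3 |
| 0.500 | 6.8 | 88.4 |
| 1.00 | 11.9 | 83.8 |
| 2.50 | 19.8 | 78.0 |

(scatter of a reading: 0.5 percentage points)

- which one finishes higher in amount of X, in percent of the Z charged ("neither" within 2 percentage points) (spring / midnight / neither)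
- amount of X at the end, in percent of the Z charged, spring
- amount of X at the end, in percent of the Z charged, midnight

- what was read earlier has a scatter of 0.5 percentage points, one standard deviation
- a reading or a percentage of X counts all its forms, free or not

Begin with the main step, Z + D → X. By charge, Z is the limiting reagent in both new flasks (0.10 M against 0.150 M in spring, 0.030 M against 0.0400 M in midnight). This step allows 100% X.

The readings do not support that. In zeta, the rate of X from the first reading to the last interval falls 2.94-fold, a far greater fall than that of Z, from 93.3% to 78.0%. X has taken 0.0198 M of the 0.10 M of D. D therefore seems to leave by a path without Z.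

Add that path, taken as second order in D, with k for the main step and k′ for the loss:

−d[D]/dt = k[Z][D] + 2k′[D][D]

d[X]/dt = k[Z][D]

Dividing the two, with [Z] at its mean and D used up:

[X]end = u·ln(1 + [D]charged/u), with u = a[Z]

Here a = k/(2k′). Epsilon's last reading, taken as its end, gives a = 0.0667, the selectivity factor of the two paths for D.

Now add the rest. Mean [Z] is the charge less half of X. Zeta, still unfinished, gives at least a = 0.0810 at 115 °C, more than at 148 °C, so a cooler hour favours X. My own reckoning puts midnight, with epsilon's a, at: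

[X]end = 18.8%

Spring passes from 100 °C to 160 °C, and no run gives an a for that course. With zeta's a, as an estimate and not a bound, spring comes to:

[X]end = 22.0%

The forecast differs from this reckoning. It says “both flasks reach equilibrium” and gives 15% for spring and 5% for midnight, with spring higher.

Spring ends at 28.8% and midnight at 18.5%, so spring finishes higher.

    Z + D ⇌ J (K = 23.0 L mol⁻¹, k = 2.00 L mol⁻¹ h⁻¹, Ea = 71.0 kJ mol⁻¹, ΔH = −28.0 kJ mol⁻¹)
    J → X (k = 0.880 h⁻¹, Ea = 121 kJ mol⁻¹)
    J → Q (k = 0.00640 h⁻¹, Ea = 126 kJ mol⁻¹)
    D + J ⇌ E (K = 20.0 L mol⁻¹, k = 6.60 L mol⁻¹ h⁻¹, Ea = 60.0 kJ mol⁻¹, ΔH = 55.0 kJ mol⁻¹)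
    D + X ⇌ G, settled at all times (K = 10.0 L mol⁻¹, ΔH = −13.0 kJ mol⁻¹)
    2 D → L (k = 5.00 L mol⁻¹ h⁻¹, Ea = 96.0 kJ mol⁻¹)
    (constants at 100 °C)

In spring, 0.0532% of the D charged stands free at 5.00 h, and L holds 0.120 M of D against 0.0288 M in X. Read back through the rule, spring gives a = 0.123, about twice midnight's, and the forward constants at 100 °C, spring's first temperature, give 0.200. Spring's a, put on the neighbour flask with 0.037 M of D, gives 16.4%, and that flask ends at 14.8%.

All runs are simulated on assumed constants; scatter was added.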